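The plan cuts the bond between the side-chain CH2 and C2 of the 2H-pyran ring (ring B). C2 carries O1, a methyl group and the C3=C4 π-bond, so it is built as an α-oxygenated, π-stabilised carbanion: a lithiated (R)-propargylic carbamate that already holds the tetramethoxyarene, the masked quinone ring C. This anion captures the primary boronic ester of the cyclohexane fragment (ring A). A 1,2-metallate shift expels the carbamate, joins both halves and fixes the fully substituted C2 stereospecifically, and oxidation puts O1 in place of boron. Semi-hydrogenation, oxidation to the quinone and displacement of a ring methoxy group by the tertiary alcohol then close ring B.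

Key step: step 12

Assumption: capture of the lithiated propargylic carbamate by the pinacol boronic ester is taken to go with retention, as for lithiated benzylic and allylic carbamates; should it prove invertive, (S)-but-3-yn-2-ol would be used in step 10.

Step 1
Reactants: 1 (R)-(−)-carvone
Product: 3 (5R,6S)-2,6-dimethyl-5-(prop-1-en-2-yl)cyclohex-2-en-1-one, via lithium dienolate 2 (not isolated)
Conditions: LiN(iPr)2, THF, −78 °C; MeI, −78 → 0 °C
Reagents that add atoms: iodomethane, CI
Why: Kinetic α′-deprotonation of the cross-conjugated enone followed by SN2 methylation (enolate alkylation) is routine for carvone, and the new C6 centre, formed mainly trans to the isopropenyl group, is erased again in step 2.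

Step 2
Reactants: 3 (5R,6S)-2,6-dimethyl-5-(prop-1-en-2-yl)cyclohex-2-en-1-one
Product: 5 tert-butyl 2-[(1S,6S)-1,3-dimethyl-2-oxo-6-(prop-1-en-2-yl)cyclohex-3-en-1-yl]acetate, via lithium enolate 4 (not isolated)
Conditions: LiN(iPr)2, THF/DMPU, −78 → 0 °C; BrCH2CO2tBu, −78 °C → rt
Reagents that add atoms: tert-butyl bromoacetate, CC(C)(C)OC(=O)CBr
Why: Enolate alkylation: the tetrasubstituted cross-conjugated lithium enolate 4 holds the neighbouring isopropenyl group pseudo-axial, so the reactive α-bromo ester should attack the opposite face and set the quaternary centre with the acetate arm trans to isopropenyl.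

Step 3
Reactants: 5 tert-butyl 2-[(1S,6S)-1,3-dimethyl-2-oxo-6-(prop-1-en-2-yl)cyclohex-3-en-1-yl]acetate
Product: 7 tert-butyl 2-[(1R)-1,3-dimethyl-2-oxocyclohex-3-en-1-yl]acetate, via methoxy hydroperoxide 6 (not isolated)
Conditions: O3, MeOH, −78 °C; N2 purge; FeSO4·7H2O, PhSH, −78 °C → rt
Reagents that add atoms: none
Why: Hydrodealkenylation (ozonolysis in methanol, reductive O–O cleavage of 6 by divalent iron, β-scission of the alkoxy radical and hydrogen-atom transfer from the thiol): ozone prefers the electron-rich isopropenyl group to the enone C=C, the spent control element leaves as formaldehyde and methyl acetate, and the quaternary centre is not touched.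

Step 4
Reactants: 7 tert-butyl 2-[(1R)-1,3-dimethyl-2-oxocyclohex-3-en-1-yl]acetate
Product: 8 tert-butyl 2-[(1R,3R)-1,3-dimethyl-2-oxocyclohexyl]acetate
Conditions: H2 (1 atm), Pd/C, EtOAc, rt
Reagents that add atoms: none
Why: Heterogeneous catalytic hydrogenation (syn addition of H2): next to the carbonyl the larger CH2CO2tBu arm prefers the pseudo-axial position and shields its face of the enone, so hydrogen should arrive from the face of the ring methyl group and place the new C3 methyl cis to the arm (3R), while the neutral medium prevents epimerisation to the more stable epimer.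

Step 5
Reactants: 8 tert-butyl 2-[(1R,3R)-1,3-dimethyl-2-oxocyclohexyl]acetate
Product: 9 tert-butyl 2-[(1R,3R)-1,3-dimethyl-2-methylidenecyclohexyl]acetate
Conditions: Zn, CH2Br2, TiCl4, THF/CH2Cl2, 0 °C → rt
Reagents that add atoms: dibromomethane, BrCBr
Why: Takai–Lombardo methylenation: the non-basic gem-dizinc/titanium reagent methylenates hindered enolisable ketones without epimerising the α-centre and does not react with the tert-butyl ester.

Step 6
Reactants: 9 tert-butyl 2-[(1R,3R)-1,3-dimethyl-2-methylidenecyclohexyl]acetate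
Product: 10 2-[(1R,3R)-1,3-dimethyl-2-methylidenecyclohexyl]ethan-1-ol
Conditions: LiAlH4, Et2O, 0 °C
Reagents that add atoms: none
Why: Hydride reduction of the ester to the primary alcohol; the isolated 1,1-disubstituted alkene is inert to LiAlH4 and no stereocentre is involved.

Step 7
Reactants: 10 2-[(1R,3R)-1,3-dimethyl-2-methylidenecyclohexyl]ethan-1-ol
Product: 11 (1R,3R)-1-(2-iodoethyl)-1,3-dimethyl-2-methylidenecyclohexane
Conditions: I2, PPh3, imidazole, CH2Cl2, 0 °C → rt
Reagents that add atoms: iodine, II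
Why: Appel-type iodination (SN2 displacement of the alkoxyphosphonium ion by iodide) is reliable for unhindered primary alcohols and spares the alkene.

Step 8
Reactants: 11 (1R,3R)-1-(2-iodoethyl)-1,3-dimethyl-2-methylidenecyclohexane
Product: 12 2-{2-[(1S,3R)-1,3-dimethyl-2-methylidenecyclohexyl]ethyl}-4,4,5,5-tetramethyl-1,3,2-dioxaborolane (same spatial arrangement as 11; the descriptor changes only because boron ranks below carbon)
Conditions: B2pin2, CuI (10 mol %), PPh3 (13 mol %), LiOMe, DMF, rt
Reagents that add atoms: bis(pinacolato)diboron, CC1(C)OB(OC1(C)C)B1OC(C)(C)C(C)(C)O1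
Why: Copper-catalysed borylation of a primary alkyl iodide with B2pin2 under mild alkoxide activation gives the pinacol boronic ester, and the 4-pentenyl-type relation of the chain end to the alkene makes cyclisation of any radical intermediate too slow to compete.

Step 9
Reactants: 13 1,2,4,5-tetramethoxybenzene
Product: 15 3-iodo-1,2,4,5-tetramethoxybenzene, via aryllithium 14 (not isolated)
Conditions: nBuLi, THF, 0 °C → rt; I2, −78 °C → rt
Reagents that add atoms: iodine, II
Why: Directed ortho-lithiation at one of the two equivalent C–H positions flanked by methoxy groups followed by iodine quench.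

Step 10
Reactants: 16 (R)-but-3-yn-2-ol
Product: 17 (2R)-but-3-yn-2-yl N,N-diisopropylcarbamate
Conditions: iPr2NC(O)Cl, Et3N, CH2Cl2, reflux
Reagents that add atoms: N,N-diisopropylcarbamoyl chloride, CC(C)N(C(C)C)C(=O)Cl
Why: O-Carbamoylation of the secondary alcohol at oxygen only, so that the (R)-centre of the chiral-pool alcohol is carried over unchanged.

Step 11
Reactants: 15 3-iodo-1,2,4,5-tetramethoxybenzene; 17 (2R)-but-3-yn-2-yl N,N-diisopropylcarbamate
Product: 18 (2R)-4-(2,3,5,6-tetramethoxyphenyl)but-3-yn-2-yl N,N-diisopropylcarbamate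
Conditions: PdCl2(PPh3)2 (5 mol %), CuI (10 mol %), Et3N/DMF, 60 °C
Reagents that add atoms: none
Why: Sonogashira coupling of an aryl iodide with a terminal alkyne; gentle heating compensates for the two ortho methoxy groups and the poor leaving ability of the dialkylcarbamate keeps the propargylic centre intact.

Step 12
Reactants: 18 (2R)-4-(2,3,5,6-tetramethoxyphenyl)but-3-yn-2-yl N,N-diisopropylcarbamate; 12 2-{2-[(1S,3R)-1,3-dimethyl-2-methylidenecyclohexyl]ethyl}-4,4,5,5-tetramethyl-1,3,2-dioxaborolane
Product: 22 (3S)-5-[(1R,3R)-1,3-dimethyl-2-methylidenecyclohexyl]-3-methyl-1-(2,3,5,6-tetramethoxyphenyl)pent-1-yn-3-ol, via lithiated carbamate 19 (not isolated), via boronate complex 20 (not isolated), via tertiary boronic ester 21 (not isolated)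
Conditions: 18, sBuLi, TMEDA, Et2O, −78 °C, 15 min; 12 in Et2O, −78 °C, 1 h, then → rt; aq NaOH, H2O2, THF, 0 °C → rt
Reagents that add atoms: hydrogen peroxide, OO
Why: sBuLi/TMEDA removes the propargylic hydrogen of 18, which is acidified by the alkyne and reached through coordination to the carbamate C=O, with retention to give 19; boronic ester 12 is captured with retention to give boronate 20, on warming its primary alkyl group migrates from boron to carbon anti-periplanar to the leaving carbamate (1,2-metallate shift with inversion at carbon), which makes the CH2–C bond and gives 21, and alkaline H2O2 replaces boron by oxygen with retention. The closest known reaction type is the lithiation–borylation–oxidation of enantioenriched secondary propargylic, allylic and benzylic carbamates with pinacol boronic esters, an established stereospecific entry to tertiary alcohols. No ring is closed in this step. The one new stereocentre, the carbinol carbon that becomes C2 of ring B, is controlled only by the (R)-centre of 18: in the net result the alkyl chain takes the place of hydrogen and oxygen keeps its place, which gives (S). Three selectivities are needed: lithiation at the propargylic carbon and not at the arene C–H between two methoxy groups (secured by the far higher kinetic acidity at −78 °C and by one equivalent of base), capture at the α-carbon and not at the allenyl terminus (secured by the two ortho methoxy groups that block that terminus), and capture before the anion loses its configuration (secured by a short lithiation time at −78 °C in Et2O). The exocyclic alkene of 12 and the aryl ethers are inert to every reagent used.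

Step 13
Reactants: 22 (3S)-5-[(1R,3R)-1,3-dimethyl-2-methylidenecyclohexyl]-3-methyl-1-(2,3,5,6-tetramethoxyphenyl)pent-1-yn-3-ol
Product: 23 (1Z,3S)-5-[(1R,3R)-1,3-dimethyl-2-methylidenecyclohexyl]-3-methyl-1-(2,3,5,6-tetramethoxyphenyl)pent-1-en-3-ol
Conditions: H2 (1 atm), Pd/CaCO3 poisoned with Pb(OAc)2, quinoline, EtOAc, rt
Reagents that add atoms: none
Why: Lindlar semi-hydrogenation: syn delivery of one equivalent of H2 to the alkyne on the poisoned palladium surface gives the Z-alkene that ring B needs, and the hindered exocyclic methylene group does not compete.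

Step 14
Reactants: 23 (1Z,3S)-5-[(1R,3R)-1,3-dimethyl-2-methylidenecyclohexyl]-3-methyl-1-(2,3,5,6-tetramethoxyphenyl)pent-1-en-3-ol
Product: 24 3-[(1Z,3S)-5-[(1R,3R)-1,3-dimethyl-2-methylidenecyclohexyl]-3-hydroxy-3-methylpent-1-en-1-yl]-2,5-dimethoxycyclohexa-2,5-diene-1,4-dione
Conditions: (NH4)2Ce(NO3)6 (2.2 equiv), MeCN/H2O, 0 °C, 10 min
Reagents that add atoms: water, O
Why: Oxidative demethylation of a 1,4-dimethoxyarene by tetravalent cerium (two one-electron oxidations with ipso attack of water): the very electron-rich arene is oxidised within minutes at 0 °C before the alkenes or the alcohol react, and because of the local symmetry of the arene either para pair gives the same 2,5-dimethoxyquinone.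

Step 15
Reactants: 24 3-[(1Z,3S)-5-[(1R,3R)-1,3-dimethyl-2-methylidenecyclohexyl]-3-hydroxy-3-methylpent-1-en-1-yl]-2,5-dimethoxycyclohexa-2,5-diene-1,4-dione
Product: 25 metachromin E, (2S)-2-{2-[(1R,3R)-1,3-dimethyl-2-methylidenecyclohexyl]ethyl}-6-methoxy-2-methyl-2H-chromene-5,8-dione
Conditions: Cs2CO3 (0.5 equiv), 4 Å molecular sieves, MeCN, rt
Reagents that add atoms: none
Why: Intramolecular addition–elimination on a methoxyquinone (vinylogous transesterification, 6-endo-trig): the Z-alkene holds the alkoxide next to the methoxy-bearing quinone carbon, methoxide is expelled and held as methanol by the sieves, and since only the O–C(quinone) bond is formed the C2 configuration is retained.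

Compound list
1 | (R)-(−)-carvone | O=C1C(C)=CC[C@@H](C(C)=C)C1 | starting material
2 | lithium dienolate of carvone | [Li]OC1=C[C@H](C(C)=C)CC=C1C | intermediate
3 | (5R,6S)-2,6-dimethyl-5-(prop-1-en-2-yl)cyclohex-2-en-1-one (6-methylcarvone; major trans epimer) | O=C1C(C)=CC[C@@H](C(C)=C)[C@@H]1C | intermediate
4 | lithium enolate of 6-methylcarvone | [Li]OC1=C(C)[C@H](C(C)=C)CC=C1C | intermediate
5 | tert-butyl 2-[(1S,6S)-1,3-dimethyl-2-oxo-6-(prop-1-en-2-yl)cyclohex-3-en-1-yl]acetate | O=C1C(C)=CC[C@@H](C(C)=C)[C@]1(C)CC(=O)OC(C)(C)C | intermediate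
6 | α-methoxy hydroperoxide from ozonolysis of 5 in methanol (new acetal carbon unassigned) | O=C1C(C)=CC[C@@H](C(C)(OC)OO)[C@]1(C)CC(=O)OC(C)(C)C | intermediate
7 | tert-butyl 2-[(1R)-1,3-dimethyl-2-oxocyclohex-3-en-1-yl]acetate | O=C1C(C)=CCC[C@]1(C)CC(=O)OC(C)(C)C | intermediate
8 | tert-butyl 2-[(1R,3R)-1,3-dimethyl-2-oxocyclohexyl]acetate | O=C1[C@H](C)CCC[C@]1(C)CC(=O)OC(C)(C)C | intermediate
9 | tert-butyl 2-[(1R,3R)-1,3-dimethyl-2-methylidenecyclohexyl]acetate | C=C1[C@H](C)CCC[C@]1(C)CC(=O)OC(C)(C)C | intermediate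
10 | 2-[(1R,3R)-1,3-dimethyl-2-methylidenecyclohexyl]ethan-1-ol | C=C1[C@H](C)CCC[C@]1(C)CCO | intermediate
11 | (1R,3R)-1-(2-iodoethyl)-1,3-dimethyl-2-methylidenecyclohexane | C=C1[C@H](C)CCC[C@]1(C)CCI | intermediate
12 | 2-{2-[(1S,3R)-1,3-dimethyl-2-methylidenecyclohexyl]ethyl}-4,4,5,5-tetramethyl-1,3,2-dioxaborolane | C=C1[C@H](C)CCC[C@]1(C)CCB2OC(C)(C)C(C)(C)O2 | intermediate
13 | 1,2,4,5-tetramethoxybenzene | COc1cc(OC)c(OC)cc1OC | starting material
14 | (2,3,5,6-tetramethoxyphenyl)lithium | [Li]c1c(OC)c(OC)cc(OC)c1OC | intermediate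
15 | 3-iodo-1,2,4,5-tetramethoxybenzene | Ic1c(OC)c(OC)cc(OC)c1OC | intermediate
16 | (R)-but-3-yn-2-ol | C[C@@H](O)C#C | starting material
17 | (2R)-but-3-yn-2-yl N,N-diisopropylcarbamate | C[C@@H](OC(=O)N(C(C)C)C(C)C)C#C | intermediate
18 | (2R)-4-(2,3,5,6-tetramethoxyphenyl)but-3-yn-2-yl N,N-diisopropylcarbamate | C[C@@H](OC(=O)N(C(C)C)C(C)C)C#Cc1c(OC)c(OC)cc(OC)c1OC | intermediate
19 | α-lithiated carbamate from 18 (Li in the place of H) | C[C@@]([Li])(OC(=O)N(C(C)C)C(C)C)C#Cc1c(OC)c(OC)cc(OC)c1OC | intermediate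
20 | lithium boronate complex of 19 and 12 (B in the place of Li) | [Li+].C[C@@]([B-]1(CC[C@@]2(C)CCC[C@@H](C)C2=C)OC(C)(C)C(C)(C)O1)(OC(=O)N(C(C)C)C(C)C)C#Cc3c(OC)c(OC)cc(OC)c3OC | intermediate
21 | 2-[(3R)-5-[(1R,3R)-1,3-dimethyl-2-methylidenecyclohexyl]-3-methyl-1-(2,3,5,6-tetramethoxyphenyl)pent-1-yn-3-yl]-4,4,5,5-tetramethyl-1,3,2-dioxaborolane | C[C@](B1OC(C)(C)C(C)(C)O1)(CC[C@@]2(C)CCC[C@@H](C)C2=C)C#Cc3c(OC)c(OC)cc(OC)c3OC | intermediate
22 | (3S)-5-[(1R,3R)-1,3-dimethyl-2-methylidenecyclohexyl]-3-methyl-1-(2,3,5,6-tetramethoxyphenyl)pent-1-yn-3-ol | C=C1[C@H](C)CCC[C@]1(C)CC[C@@](O)(C)C#Cc2c(OC)c(OC)cc(OC)c2OC | intermediate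
23 | (1Z,3S)-5-[(1R,3R)-1,3-dimethyl-2-methylidenecyclohexyl]-3-methyl-1-(2,3,5,6-tetramethoxyphenyl)pent-1-en-3-ol | C=C1[C@H](C)CCC[C@]1(C)CC[C@@](O)(C)/C=C\c2c(OC)c(OC)cc(OC)c2OC | intermediate
24 | 3-[(1Z,3S)-5-[(1R,3R)-1,3-dimethyl-2-methylidenecyclohexyl]-3-hydroxy-3-methylpent-1-en-1-yl]-2,5-dimethoxycyclohexa-2,5-diene-1,4-dione | C=C1[C@H](C)CCC[C@]1(C)CC[C@@](O)(C)/C=C\C2=C(OC)C(=O)C=C(OC)C2=O | intermediate
25 | metachromin E, (2S)-2-{2-[(1R,3R)-1,3-dimethyl-2-methylidenecyclohexyl]ethyl}-6-methoxy-2-methyl-2H-chromene-5,8-dione | C=C1[C@H](C)CCC[C@]1(C)CC[C@@]1(C)C=CC2=C(O1)C(=O)C=C(OC)C2=O | target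

Total step count: 15
Longest linear sequence: 12 steps (steps 1–8 and 12–15)

Steps most likely to fail

1. Step 12. The aryl-conjugated lithiated carbamate may lose its configuration before it is captured, or boron may be taken up at the allenyl terminus.
- The fallback sets out from 11, 15 and 16 and comes back at 22.
- Sonogashira coupling of 15 with 16 gives (2R)-4-(2,3,5,6-tetramethoxyphenyl)but-3-yn-2-ol F1.
- MnO2 oxidation gives 4-(2,3,5,6-tetramethoxyphenyl)but-3-yn-2-one F2.
- Iodide 11 and Mg in Et2O give {2-[(1R,3R)-1,3-dimethyl-2-methylidenecyclohexyl]ethyl}magnesium iodide F3.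
- F3 is added to F2 in toluene at low temperature in the presence of one equivalent of a chiral tridentate N,N,O ligand derived from trans-1,2-diaminocyclohexane. This is a ligand-mediated asymmetric Grignard addition to a methyl ketone.
- The same C–C bond is made under reagent control instead of substrate control, and the ligand enantiomer is chosen to give 22.

2. Step 4. Facial selectivity of the hydrogenation may be poor, or the α-centre may epimerise to the more stable epimer.
- The fallback sets out from 7 and comes back at 11.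
- Luche reduction (NaBH4, CeCl3·7H2O, MeOH) should deliver hydride anti to the acetate arm. This gives tert-butyl 2-[(1R,2S)-2-hydroxy-1,3-dimethylcyclohex-3-en-1-yl]acetate F4.
- NaH in THF closes the cis-fused lactone (3aR,7aS)-3a,7-dimethyl-3a,4,5,7a-tetrahydro-1-benzofuran-2(3H)-one F5.
- The lactone ring closes the concave face, so H2 over Pd/C should add from the convex face. This gives (3aR,7R,7aR)-3a,7-dimethylhexahydro-1-benzofuran-2(3H)-one F6.
- LiAlH4 gives (1R,2R,6R)-2-(2-hydroxyethyl)-2,6-dimethylcyclohexan-1-ol F7.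
- Selective Appel iodination of the primary hydroxyl gives (1R,2R,6R)-2-(2-iodoethyl)-2,6-dimethylcyclohexan-1-ol F8.
- Dess–Martin oxidation gives (2R,6R)-2-(2-iodoethyl)-2,6-dimethylcyclohexan-1-one F9.
- Takai–Lombardo methylenation of F9 gives 11.

3. Step 14. In the acidic cerium medium the tertiary allylic alcohol next to the electron-rich arene may ionise, which would lead to dehydration or loss of the C2 configuration.
- The fallback sets out from 22 and comes back at 24.
- The acid-robust propargylic alcohol 22 is oxidised first with (NH4)2Ce(NO3)6. This gives 3-[(3S)-5-[(1R,3R)-1,3-dimethyl-2-methylidenecyclohexyl]-3-hydroxy-3-methylpent-1-yn-1-yl]-2,5-dimethoxycyclohexa-2,5-diene-1,4-dione F10.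
- H2 over Pd/CaCO3 poisoned with Pb(OAc)2 reduces the quinone to the hydroquinone and the alkyne to the Z-alkene. This gives 2-[(1Z,3S)-5-[(1R,3R)-1,3-dimethyl-2-methylidenecyclohexyl]-3-hydroxy-3-methylpent-1-en-1-yl]-3,6-dimethoxybenzene-1,4-diol F11.
- Neutral re-oxidation of F11 with Ag2O in Et2O gives 24.

Further compounds
F1 | step 12 | (2R)-4-(2,3,5,6-tetramethoxyphenyl)but-3-yn-2-ol | C[C@@H](O)C#Cc1c(OC)c(OC)cc(OC)c1OC
F2 | step 12 | 4-(2,3,5,6-tetramethoxyphenyl)but-3-yn-2-one | CC(=O)C#Cc1c(OC)c(OC)cc(OC)c1OC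
F3 | step 12 | {2-[(1R,3R)-1,3-dimethyl-2-methylidenecyclohexyl]ethyl}magnesium iodide | I[Mg]CC[C@@]1(C)CCC[C@@H](C)C1=C
F4 | step 4 | tert-butyl 2-[(1R,2S)-2-hydroxy-1,3-dimethylcyclohex-3-en-1-yl]acetate | O[C@@H]1C(C)=CCC[C@]1(C)CC(=O)OC(C)(C)C
F5 | step 4 | (3aR,7aS)-3a,7-dimethyl-3a,4,5,7a-tetrahydro-1-benzofuran-2(3H)-one | O1[C@@H]2C(C)=CCC[C@]2(C)CC1=O
F6 | step 4 | (3aR,7R,7aR)-3a,7-dimethylhexahydro-1-benzofuran-2(3H)-one | O1[C@@H]2[C@H](C)CCC[C@]2(C)CC1=O
F7 | step 4 | (1R,2R,6R)-2-(2-hydroxyethyl)-2,6-dimethylcyclohexan-1-ol | O[C@@H]1[C@H](C)CCC[C@]1(C)CCO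
F8 | step 4 | (1R,2R,6R)-2-(2-iodoethyl)-2,6-dimethylcyclohexan-1-ol | O[C@@H]1[C@H](C)CCC[C@]1(C)CCI
F9 | step 4 | (2R,6R)-2-(2-iodoethyl)-2,6-dimethylcyclohexan-1-one | O=C1[C@H](C)CCC[C@]1(C)CCI
F10 | step 14 | 3-[(3S)-5-[(1R,3R)-1,3-dimethyl-2-methylidenecyclohexyl]-3-hydroxy-3-methylpent-1-yn-1-yl]-2,5-dimethoxycyclohexa-2,5-diene-1,4-dione | C=C1[C@H](C)CCC[C@]1(C)CC[C@@](O)(C)C#CC2=C(OC)C(=O)C=C(OC)C2=O
F11 | step 14 | 2-[(1Z,3S)-5-[(1R,3R)-1,3-dimethyl-2-methylidenecyclohexyl]-3-hydroxy-3-methylpent-1-en-1-yl]-3,6-dimethoxybenzene-1,4-diol | C=C1[C@H](C)CCC[C@]1(C)CC[C@@](O)(C)/C=C\c2c(OC)c(O)cc(OC)c2O
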